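**Retrosynthetic overview**
1. Target ⇒ Z-diene from a C12 aldehyde (α-iodo-olefination, then vinyl coupling) ⇒ 6,7-diacetoxy-8-hydroxy ring B ⇒ ring-B 8-hydroxy-5-en-7-one 15 (C5=C6 reduction, C6 hydroxylation, C7 reduction).
2. Feature: in ring B the C7 oxygen and the tertiary C8 carbinol (C8–OH, C8–CH3), next to C9, form an α-ketol. It is the product of a 1,2-shift of C9 from C7 to the acetyl carbon (future C8) of a 7-acetyl-7-hydroxy five-membered ring (C5, C6, C7, C9, C10).
3. Key disconnection C8–C9: 15 ⇒ hydrindene ketol 14, by a base-mediated α-ketol ring expansion through the non-chelated anti rotamer, the only mode that carries the C7 configuration of 14 correctly into C8.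
4. 14 ⇒ hydrindenone 11 (acetyl anion equivalent added anti to the C9 chain) ⇒ enone 6 (C9 chain by aldol, dehydration, face-selective hydrogenation) ⇒ ketone 1 (C10 by decarboxylative asymmetric allylation; Wacker oxidation; aldol condensation).
5. Ring order: ring A (from the cyclohexanone), then the five-membered ring, then ring B by enlargement of that ring.

Key step: step 9

Remark 1: labdane numbering is used for all bicyclic compounds (ring A = C1–C5, C10; ring B = C5–C10; C9 carries C11–C12). The target SMILES defines an ent-labdane: the C10 methyl, C9 chain, C8 methyl and C7 acetate lie on one face; H5, the C6 acetate and the C8 hydroxyl on the other.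
Remark 2 (assumption): the (S)-phosphinooxazoline ligand is taken to give (S)-4, as in the 2-allyl-2-methylcyclohexanone series; if the sense is opposite, the (R)-ligand is used.
Remark 3: the C12 oxygen is carried as a tert-butyldimethylsilyl ether, because a benzyl ether would be lost in the dissolving-metal step 10.

**Step 1**
Reactants: 1 2,2,6-trimethylcyclohexan-1-one; 2 allyl chloroformate
Product: 3 allyl 2,6,6-trimethylcyclohex-1-en-1-yl carbonate
Conditions: LiN(SiMe3)2, THF, 0 °C; then 2, −78 °C → rt
Reagents that add atoms: none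
Why: O-acylation of the only possible lithium enolate by the chloroformate gives the allyl enol carbonate (enol carbonate formation).

**Step 2**
Reactants: 3 allyl 2,6,6-trimethylcyclohex-1-en-1-yl carbonate
Product: 4 (S)-2-allyl-2,6,6-trimethylcyclohexan-1-one
Conditions: Pd2(dba)3 (2.5 mol%), (S)-4-tert-butyl-2-[2-(diphenylphosphino)phenyl]-4,5-dihydrooxazole (6 mol%), THF, 25 °C
Reagents that add atoms: none
Why: Decarboxylative asymmetric allylic alkylation (Tsuji allylation): ionisation and loss of CO2 give a π-allylpalladium enolate pair that recombines within the chiral ligand sphere and sets the quaternary C10 centre.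

**Step 3**
Reactants: 4 (S)-2-allyl-2,6,6-trimethylcyclohexan-1-one
Product: 5 (S)-2,2,6-trimethyl-6-(2-oxopropyl)cyclohexan-1-one
Conditions: PdCl2 (10 mol%), Cu(OAc)2 (20 mol%), O2 (1 atm), DMA–H2O, rt
Reagents that add atoms: water, O
Why: Wacker oxidation of the terminal alkene (Markovnikov hydroxypalladation, β-hydride elimination) gives the methyl ketone without touching the quaternary centre.

**Step 4**
Reactants: 5 (S)-2,2,6-trimethyl-6-(2-oxopropyl)cyclohexan-1-one
Product: 6 (S)-4,4,7a-trimethyl-1,4,5,6,7,7a-hexahydro-2H-inden-2-one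
Conditions: KOH (0.5 equiv), xylenes, 110 °C, water separator
Reagents that add atoms: none
Why: Intramolecular aldol condensation of the methyl ketone enolate onto the ring carbonyl closes the five-membered ring as the cyclopentenone (C7 carbonyl, C5=C6), driven by azeotropic removal of water.

**Step 5**
Reactants: 6 (S)-4,4,7a-trimethyl-1,4,5,6,7,7a-hexahydro-2H-inden-2-one; 7 (tert-butyldimethylsilyloxy)acetaldehyde
Product: 8 (7aS)-1-[2-(tert-butyldimethylsilyloxy)-1-hydroxyethyl]-4,4,7a-trimethyl-1,4,5,6,7,7a-hexahydro-2H-inden-2-one (diastereomer mixture at C9 and C11)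
Conditions: LiN(iPr)2, THF, −78 °C; 7; then aq. NH4Cl
Reagents that add atoms: none
Why: Kinetic deprotonation can occur only at the α′-methylene C9 (both γ-positions are quaternary), and the cross-conjugated lithium enolate adds to the aldehyde (aldol addition); both new centres are removed in step 6.

**Step 6**
Reactants: 8 aldol adduct
Product: 10 (7aR)-1-[2-(tert-butyldimethylsilyloxy)ethylidene]-4,4,7a-trimethyl-1,4,5,6,7,7a-hexahydro-2H-inden-2-one (E/Z mixture), via C11 methanesulfonate 9 (not isolated)
Conditions: MsCl, Et3N, CH2Cl2, 0 °C; then DBU, rt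
Reagents that add atoms: none
Why: Mesylation followed by E1cB elimination through the C9 enolate gives the exocyclic alkylidene ketone; the alkene geometry is of no consequence.

**Step 7**
Reactants: 10 alkylidene dienone
Product: 11 (1S,7aS)-1-[2-(tert-butyldimethylsilyloxy)ethyl]-4,4,7a-trimethyl-1,4,5,6,7,7a-hexahydro-2H-inden-2-one (C9 chain cis to the C10 methyl)
Conditions: H2 (1 atm), 5% Pd/C, EtOAc, rt, stopped after one equivalent
Reagents that add atoms: none
Why: Heterogeneous hydrogenation of the exposed exocyclic enone double bond should deliver hydrogen to C9 from the face opposite the angular C10 methyl (as in hydrogenation of steroidal 17(20)-enes anti to C18), which leaves the chain cis to that methyl; C5=C6, flanked by two quaternary carbons, should not be reduced.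

**Step 8**
Reactants: 11 C9-substituted hydrindenone; 12 ethyl vinyl ether
Product: 14 1-[(1S,2R,7aS)-1-[2-(tert-butyldimethylsilyloxy)ethyl]-2-hydroxy-4,4,7a-trimethyl-2,4,5,6,7,7a-hexahydro-1H-inden-2-yl]ethan-1-one (7-acetyl-7-hydroxy hydrindene; acetyl trans and hydroxyl cis to the C9 chain), via 1-ethoxyvinyl carbinol 13 (not isolated)
Conditions: 12, t-BuLi, THF, −78 → 0 °C; CeCl3, −78 °C; 11; then 0.5 M aq. HCl, THF, 0 °C
Reagents that add atoms: water, O
Why: The organocerium acyl-anion equivalent adds 1,2 to the C7 ketone from the face opposite the C9 chain and the C10 methyl (CeCl3 suppresses enolisation and C9 epimerisation), which sets C7; brief dilute acid hydrolyses the enol ether to the methyl ketone.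

**Step 9**
Reactants: 14 7-acetyl-7-hydroxy hydrindene
Product: 15 (8R,9S,10S)-12-(tert-butyldimethylsilyloxy)-8-hydroxy-13,14,15,16-tetranorlabd-5-en-7-one (8-OH trans and 8-CH3 cis to the C9 chain)
Conditions: KOH (0.3 equiv), degassed MeOH, 25 → 40 °C
Reagents that add atoms: none
Why: Methanolic hydroxide reversibly ionises the tertiary C7 hydroxyl, and the alkoxide pushes the C7–C9 ring bond with its electron pair onto the acetyl carbon (C8) while C7 becomes the carbonyl, C9 migrating with retention (α-ketol rearrangement; closest known case: the base-mediated D-homoannulation of 17-hydroxy-20-keto steroids). Ring B is closed by one-carbon ring enlargement, C8 being inserted into the C7–C9 bond of the five-membered ring (C5, C6, C7, C9, C10) through a three-centre transition state, so that only the C8–C9 bond is new. The single new stereocentre, C8, is fixed by the rotamer about C7–C8: with potassium in methanol no chelate forms, the alkoxide and the acetyl oxygen lie anti, and C9 then enters the acetyl face that leaves the new hydroxyl on the ring face opposite to the one held by the C7 hydroxyl, that is trans to the C9 chain, with the C8 methyl cis to the chain and to the C10 methyl as in the target. A chelating aluminium or boron Lewis acid would hold the two oxygens syn and give the C8 epimer from this C7 configuration, which is why a non-chelating base is specified. The step also needs C9 rather than vinylic C6 to migrate: only the C9 shift leads to the conjugated 5-en-7-one, the low point of the reversible ketol manifold, whereas a C6-shifted β,γ-unsaturated ketol can return. C9 and C10 are not touched and the C7 stereocentre is consumed.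

**Step 10**
Reactants: 15 ring-B enone ketol
Product: 16 (5R,8R,9S,10R)-12-(tert-butyldimethylsilyloxy)-8-hydroxy-13,14,15,16-tetranorlabdan-7-one (trans-decalin)
Conditions: Li (3 equiv), NH3(l)–THF, −78 °C; then solid NH4Cl
Reagents that add atoms: none
Why: Dissolving-metal conjugate reduction protonates C5 perpendicular to the enolate plane and gives the trans-fused decalin (H5 anti to the C10 methyl); the C8 oxygen is kept because it is present as the alkoxide with its C–O bond near the carbonyl plane.

**Step 11**
Reactants: 16 trans-decalone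
Product: 19 (5R,6S,8R,9S,10R)-12-(tert-butyldimethylsilyloxy)-6,8-dihydroxy-13,14,15,16-tetranorlabdan-7-one, via bis(trimethylsilyl) enol ether 17 (not isolated), via 6-trimethylsilyloxy ketone 18 (not isolated)
Conditions: Me3SiOTf, Et3N, CH2Cl2, 0 °C; mCPBA, CH2Cl2, −20 → 0 °C; citric acid, MeOH, rt
Reagents that add atoms: 3-chloroperoxybenzoic acid, O=C(OO)c1cccc(Cl)c1
Why: Rubottom oxidation: the enol ether can form only toward C6 (C8 is quaternary), and the peracid attacks C6=C7 from the face opposite the three axial methyls on C4, C8 and C10, which places the C6 oxygen equatorial and trans to the C10 methyl; mild acidic methanolysis removes both trimethylsilyl groups but not the primary tert-butyldimethylsilyl ether.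

**Step 12**
Reactants: 19 6,8-dihydroxy-7-ketone
Product: 20 (5R,6S,7R,8R,9S,10R)-12-(tert-butyldimethylsilyloxy)-13,14,15,16-tetranorlabdane-6,7,8-triol
Conditions: NaBH4, MeOH, 0 °C
Reagents that add atoms: none
Why: Borohydride reduction by axial attack from the face of H5 and H9, away from the axial C8 methyl, gives the equatorial C7 alcohol, trans to both neighbouring hydroxyls.

**Step 13**
Reactants: 20 triol
Product: 21 (5R,6S,7R,8R,9S,10R)-12-(tert-butyldimethylsilyloxy)-8-hydroxy-13,14,15,16-tetranorlabdane-6,7-diyl diacetate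
Conditions: Ac2O, pyridine, DMAP (cat.), CH2Cl2, rt
Reagents that add atoms: acetic anhydride, CC(=O)OC(C)=O
Why: DMAP-catalysed acylation esterifies the two secondary equatorial alcohols, while the hindered tertiary C8 hydroxyl is not acetylated under these conditions.

**Step 14**
Reactants: 21 silyl ether diacetate
Product: 22 (5R,6S,7R,8R,9S,10R)-8,12-dihydroxy-13,14,15,16-tetranorlabdane-6,7-diyl diacetate
Conditions: HF·pyridine, THF–pyridine, 0 °C → rt
Reagents that add atoms: none
Why: Buffered fluoride desilylation frees the primary alcohol under conditions that leave the acetates in place and do not promote acyl migration.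

**Step 15**
Reactants: 22 diol diacetate
Product: 24 (5R,6S,7R,8R,9S,10R)-8,12-epoxy-12-hydroxy-13,14,15,16-tetranorlabdane-6,7-diyl diacetate (trans-fused lactol; anomer mixture), via hydroxy aldehyde 23 (not isolated)
Conditions: (COCl)2, DMSO, CH2Cl2, −78 °C; Et3N, −78 → 0 °C
Reagents that add atoms: none
Why: Swern oxidation of the primary alcohol gives the C12 aldehyde, which closes onto the C8 hydroxyl as the five-membered lactol only after the oxidant is spent, so that over-oxidation to the lactone is avoided.

**Step 16**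
Reactants: 24 lactol; 25 ethyltriphenylphosphonium iodide
Product: 26 (5R,6S,7R,8R,9S,10R,12Z)-8-hydroxy-13-iodo-14,15-dinorlabd-12-ene-6,7-diyl diacetate
Conditions: 25, n-BuLi, THF, rt; I2, −78 °C; NaN(SiMe3)2, −20 °C; 24, −78 °C → rt (ylide in excess)
Reagents that add atoms: iodine, II
Why: Stork–Zhao-type Wittig olefination with the α-iodo ylide on the open hydroxy aldehyde 23 (the excess ylide opens the lactol): the kinetically formed cis-oxaphosphetane places iodine cis to C11 and the methyl trans, which should give the Z-iodoalkene.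

**Step 17**
Reactants: 26 Z-iodoalkene; 27 tributyl(vinyl)stannane
Product: 28 (5R,6S,7R,8R,9S,10R,12Z)-8-hydroxylabda-12,14-diene-6,7-diyl diacetate
Conditions: Pd(PPh3)4 (5 mol%), CuI (10 mol%), DMF, rt → 40 °C
Reagents that add atoms: none
Why: Stille coupling (oxidative addition, tin-to-palladium transmetalation, reductive elimination) replaces iodine by vinyl with retention of alkene geometry under neutral conditions that the acetates and the free tertiary alcohol tolerate.

**Compound list**
1 | 2,2,6-trimethylcyclohexan-1-one (racemic) | CC1CCCC(C)(C)C1=O | starting material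
2 | allyl chloroformate | C=CCOC(Cl)=O | starting material
3 | allyl 2,6,6-trimethylcyclohex-1-en-1-yl carbonate | C=CCOC(=O)OC1=C(C)CCCC1(C)C | intermediate
4 | (S)-2-allyl-2,6,6-trimethylcyclohexan-1-one | C=CC[C@]1(C)CCCC(C)(C)C1=O | intermediate
5 | (S)-2,2,6-trimethyl-6-(2-oxopropyl)cyclohexan-1-one | CC(=O)C[C@]1(C)CCCC(C)(C)C1=O | intermediate
6 | (S)-4,4,7a-trimethyl-1,4,5,6,7,7a-hexahydro-2H-inden-2-one | O=C1C=C2C(C)(C)CCC[C@@]2(C)C1 | intermediate
7 | (tert-butyldimethylsilyloxy)acetaldehyde | O=CCO[Si](C)(C)C(C)(C)C | starting material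
8 | C9 aldol adduct of 6 and 7 (mixture at C9 and C11) | O=C1C=C2C(C)(C)CCC[C@@]2(C)C1C(O)CO[Si](C)(C)C(C)(C)C | intermediate
9 | C11 methanesulfonate of 8 | O=C1C=C2C(C)(C)CCC[C@@]2(C)C1C(OS(C)(=O)=O)CO[Si](C)(C)C(C)(C)C | intermediate
10 | (7aR)-1-[2-(tert-butyldimethylsilyloxy)ethylidene]-4,4,7a-trimethyl-1,4,5,6,7,7a-hexahydro-2H-inden-2-one (E/Z mixture) | O=C1C=C2C(C)(C)CCC[C@@]2(C)C1=CCO[Si](C)(C)C(C)(C)C | intermediate
11 | (1S,7aS)-1-[2-(tert-butyldimethylsilyloxy)ethyl]-4,4,7a-trimethyl-1,4,5,6,7,7a-hexahydro-2H-inden-2-one | O=C1C=C2C(C)(C)CCC[C@@]2(C)[C@@H]1CCO[Si](C)(C)C(C)(C)C | intermediate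
12 | ethyl vinyl ether | C=COCC | starting material
13 | (1S,2R,7aS)-1-[2-(tert-butyldimethylsilyloxy)ethyl]-2-(1-ethoxyvinyl)-4,4,7a-trimethyl-2,4,5,6,7,7a-hexahydro-1H-inden-2-ol | C=C(OCC)[C@@]1(O)C=C2C(C)(C)CCC[C@@]2(C)[C@@H]1CCO[Si](C)(C)C(C)(C)C | intermediate
14 | 1-[(1S,2R,7aS)-1-[2-(tert-butyldimethylsilyloxy)ethyl]-2-hydroxy-4,4,7a-trimethyl-2,4,5,6,7,7a-hexahydro-1H-inden-2-yl]ethan-1-one | CC(=O)[C@@]1(O)C=C2C(C)(C)CCC[C@@]2(C)[C@@H]1CCO[Si](C)(C)C(C)(C)C | intermediate
15 | (8R,9S,10S)-12-(tert-butyldimethylsilyloxy)-8-hydroxy-13,14,15,16-tetranorlabd-5-en-7-one | CC(C)(C)[Si](C)(C)OCC[C@@H]1[C@@](C)(O)C(=O)C=C2C(C)(C)CCC[C@]21C | intermediate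
16 | (5R,8R,9S,10R)-12-(tert-butyldimethylsilyloxy)-8-hydroxy-13,14,15,16-tetranorlabdan-7-one | CC(C)(C)[Si](C)(C)OCC[C@@H]1[C@@](C)(O)C(=O)C[C@@H]2C(C)(C)CCC[C@]21C | intermediate
17 | 7,8-bis(trimethylsilyloxy)-6-ene from 16 | CC(C)(C)[Si](C)(C)OCC[C@@H]1[C@@](C)(O[Si](C)(C)C)C(O[Si](C)(C)C)=C[C@@H]2C(C)(C)CCC[C@]21C | intermediate
18 | 6,8-bis(trimethylsilyloxy)-7-ketone | CC(C)(C)[Si](C)(C)OCC[C@@H]1[C@@](C)(O[Si](C)(C)C)C(=O)[C@@H](O[Si](C)(C)C)[C@@H]2C(C)(C)CCC[C@]21C | intermediate
19 | (5R,6S,8R,9S,10R)-12-(tert-butyldimethylsilyloxy)-6,8-dihydroxy-13,14,15,16-tetranorlabdan-7-one | CC(C)(C)[Si](C)(C)OCC[C@@H]1[C@@](C)(O)C(=O)[C@@H](O)[C@@H]2C(C)(C)CCC[C@]21C | intermediate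
20 | (5R,6S,7R,8R,9S,10R)-12-(tert-butyldimethylsilyloxy)-13,14,15,16-tetranorlabdane-6,7,8-triol | CC(C)(C)[Si](C)(C)OCC[C@@H]1[C@@](C)(O)[C@H](O)[C@@H](O)[C@@H]2C(C)(C)CCC[C@]21C | intermediate
21 | 6,7-diacetate of 20 | CC(C)(C)[Si](C)(C)OCC[C@@H]1[C@@](C)(O)[C@H](OC(C)=O)[C@@H](OC(C)=O)[C@@H]2C(C)(C)CCC[C@]21C | intermediate
22 | (5R,6S,7R,8R,9S,10R)-8,12-dihydroxy-13,14,15,16-tetranorlabdane-6,7-diyl diacetate | OCC[C@@H]1[C@@](C)(O)[C@H](OC(C)=O)[C@@H](OC(C)=O)[C@@H]2C(C)(C)CCC[C@]21C | intermediate
23 | 8-hydroxy-12-oxo-13,14,15,16-tetranorlabdane-6,7-diyl diacetate (open form) | O=CC[C@@H]1[C@@](C)(O)[C@H](OC(C)=O)[C@@H](OC(C)=O)[C@@H]2C(C)(C)CCC[C@]21C | intermediate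
24 | 8,12-epoxy-12-hydroxy-13,14,15,16-tetranorlabdane-6,7-diyl diacetate (lactol, anomer mixture) | OC1C[C@@H]2[C@@](C)(O1)[C@H](OC(C)=O)[C@@H](OC(C)=O)[C@@H]3C(C)(C)CCC[C@]32C | intermediate
25 | ethyltriphenylphosphonium iodide | CC[P+](c1ccccc1)(c1ccccc1)c1ccccc1.[I-] | starting material
26 | (12Z)-8-hydroxy-13-iodo-14,15-dinorlabd-12-ene-6,7-diyl diacetate | I/C(C)=C\C[C@@H]1[C@@](C)(O)[C@H](OC(C)=O)[C@@H](OC(C)=O)[C@@H]2C(C)(C)CCC[C@]21C | intermediate
27 | tributyl(vinyl)stannane | C=C[Sn](CCCC)(CCCC)CCCC | starting material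
28 | (5R,6S,7R,8R,9S,10R,12Z)-8-hydroxylabda-12,14-diene-6,7-diyl diacetate (CNP0537572.1) | C=C/C(C)=C\C[C@@H]1[C@@](C)(O)[C@H](OC(C)=O)[C@@H](OC(C)=O)[C@@H]2C(C)(C)CCC[C@]21C | target

**Total step count:** 17. **Longest linear sequence:** 17 steps (1 → 28).

**Steps most likely to fail**

Step 9. The risks are competing migration of the vinylic C6, or passage through a cation-bridged syn rotamer, which would invert C8. In that case the chelate-controlled shift of the C7-epimeric ketol is used instead, setting out from 11. Wittig ethylidenation (Ph3P=CHCH3, THF, 0 °C) should give the 7-ethylidene diene F1. Dihydroxylation of its exocyclic double bond (OsO4 cat., N-methylmorpholine N-oxide, acetone–H2O) from the face opposite the C9 chain and the C10 methyl should give the diol F2. Parikh–Doering oxidation of the secondary hydroxyl (SO3·pyridine, DMSO, iPr2NEt) should give the C7-epimeric ketol F3, with the hydroxyl trans and the acetyl cis to the chain. Al(OtBu)3 in toluene at 80–100 °C then holds both oxygens syn in an aluminium chelate, so that the C9 shift leaves the new hydroxyl on the face the old one occupied; the route is rejoined at 15.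

Step 7. The risks are hydrogen delivery to the methyl-bearing face, C9 epimerisation on the catalyst, or hydrogenolysis of the allylic C–O bond. In that case the chain is brought in as the electrophile, setting out from 6. The lithium enolate (LiN(iPr)2, THF–DMPU, −78 °C) is alkylated with commercial tert-butyl(2-iodoethoxy)dimethylsilane, so that the chain enters on the face the reagent prefers. This gives 11 directly; a residual epimer mixture can be equilibrated with DBU and separated.

Step 16. The risks are slow opening of the lactol toward a thermally labile α-iodo ylide, erosion of Z selectivity, and attack of excess ylide on the acetates. In that case the geometry is set by selective cross-coupling instead, setting out from 24. Corey–Fuchs olefination with preformed Ph3P=CBr2 (CBr4, PPh3, Zn, CH2Cl2, rt) should give the 1,1-dibromoalkene F4. Palladium-catalysed trans-selective mono-methylation (Me2Zn, PdCl2[bis(2-diphenylphosphinophenyl) ether], THF, rt; Negishi coupling) should give the Z-13-bromoalkene F5. Stille coupling with 27 (Pd(PPh3)4, CuI, DMF, 60 °C) then gives 28.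

**Further compounds**
F1 | step 9 | 7-ethylidene diene (Wittig product of 11; C9 and C10 as in 11; alkene geometry mixed) | CC=C1C=C2C(C)(C)CCC[C@@]2(C)[C@@H]1CCO[Si](C)(C)C(C)(C)C
F2 | step 9 | 7,8-diol with the C7 hydroxyl trans to the C9 chain (carbinol C8 mixed) | CC(O)[C@]1(O)C=C2C(C)(C)CCC[C@@]2(C)[C@@H]1CCO[Si](C)(C)C(C)(C)C
F3 | step 9 | 1-[(1S,2S,7aS)-1-[2-(tert-butyldimethylsilyloxy)ethyl]-2-hydroxy-4,4,7a-trimethyl-2,4,5,6,7,7a-hexahydro-1H-inden-2-yl]ethan-1-one (C7 epimer of 14) | CC(=O)[C@]1(O)C=C2C(C)(C)CCC[C@@]2(C)[C@@H]1CCO[Si](C)(C)C(C)(C)C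
F0 | step 7 | none | none
F4 | step 16 | 13,13-dibromo-8-hydroxy-14,15,16-trinorlabd-12-ene-6,7-diyl diacetate | BrC(Br)=CC[C@@H]1[C@@](C)(O)[C@H](OC(C)=O)[C@@H](OC(C)=O)[C@@H]2C(C)(C)CCC[C@]21C
F5 | step 16 | (12Z)-13-bromo-8-hydroxy-14,15-dinorlabd-12-ene-6,7-diyl diacetate | Br/C(C)=C\C[C@@H]1[C@@](C)(O)[C@H](OC(C)=O)[C@@H](OC(C)=O)[C@@H]2C(C)(C)CCC[C@]21C
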